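Remark on the chemistry (assumption): commercial D-(−)-tartaric acid is the (2S,3S) enantiomer; its C2 becomes C2 of the target with the descriptor unchanged, and its C3 is later erased as a planar radical, so the C3 descriptor drawn for open-chain compounds is immaterial. Ring numbering (C1 carbinol, C2 CHOAc, C3 CHOBz, C4=C5, C6 ketone, exocyclic C7) is used for open-chain compounds too.

## Structural features

The target is a cyclohex-2-enone (ring C1–C6, enone C4=C5–C6=O). It carries a free tertiary hydroxyl and the exocyclic benzoyloxymethyl carbon C7 at C1, an acetate at C2 and a benzoate at C3. C1, C2 and C3 are contiguous stereocentres, (1S,2S,3R): the C1 hydroxyl and the C2 acetate are cis, the C3 benzoate is trans to the acetate, and C1 is fully substituted. Fragile points are three esters placed 1,2 and 1,3 to each other and to a free tertiary alcohol (acyl migration), an α-ketol, and a γ-acyloxy enone that eliminates carboxylate and aromatises under base. The real difficulty is the oxygen pattern rather than the ring: O2 and O3, equivalent in any tartrate-type precursor, must end as acetate and benzoate next to a quaternary carbinol of defined configuration. The key step exploits that C3 is an α-benzoyloxy carbon, hence a nucleophilic radical after decarboxylation, while C4 is the β-carbon of the C6 enone; the ring bond C3–C4 is therefore a polarity-matched radical–acceptor bond whose formation closes the six-membered ring. Two properties of the open-chain precursor shape the route. A free C1 hydroxyl is γ to the activated C3 carboxyl and would lactonise, so O1 is carried as a silyl ether. Free hydroxyls at C2 or C7 are β′ to the vinyl ketone and would close a tetrahydropyranone by oxa-Michael addition, so the enone is unmasked only after O2 and O7 are acylated.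

## Logic of the disconnections

25 ⇒ 24. Only the O1–Si bond is added. Reason: with O1 free, the activated C3 carboxyl of the open-chain stage would close a γ-lactone and the α-ketol would interfere with enol ether chemistry. Gain: no skeletal simplification, but all earlier intermediates become stable. Demand: the last desilylation must be non-basic, because an alkoxide at O1 would take the acyl groups from O2 or O7 and the γ-acyloxy enone eliminates with base.

24 ⇒ 22 (through 23). The C4=C5 π bond is removed. Reason: a reductive radical conjugate addition ends at the saturated ketone. Gain: the sensitive γ-benzoyloxy enone becomes a ketone with one enolisable position (C5, since C1 is quaternary). Demand: regiodefined dehydrogenation without strong base, through a silyl enol ether and divalent palladium.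

22 ⇒ 21. The ring bond C3–C4 is cut. Reason: it joins a nucleophilic α-acyloxy radical carbon to the electrophilic terminus of a vinyl ketone. Gain: the carbocycle and the C3 stereocentre are exchanged for an open chain with only C1 and C2 defined; C3 of 21 may have either configuration. Demand: 6-endo closure in preference to 5-exo, the benzoate trans to the acetate, ring closure faster than intermolecular addition, and electron transfer to the redox-active ester before the enone.

21 ⇒ 19 + 20. The acyl O–N bond is cut. Reason: the N-acyloxyphthalimide is the electron acceptor that releases the C3 radical. Gain: a plain carboxylic acid. Demand: activation without nucleophilic catalysts (vinyl ketone present) and no free hydroxyl anywhere in 19.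

19 ⇒ 18. The C6 carbonyl with its vinyl group is traced to a 1-methoxyallene and the acid to its 4-methoxybenzyl ester. Reason: both are released by one mild acid treatment, and the Michael acceptor appears only when O2 and O7 are capped. Gain: 18 is stable to base, fluoride and acylating agents. Demand: acid mild enough to spare the tertiary silyl ether.

18 ⇒ 14 + 15 + 16. The three ester C–O bonds at O7, O3 and O2 are cut. Reason: this is where O2 and O3 are told apart, using the steric gradient created by the quaternary C1 (primary O7 and unhindered O3 take benzoyl first, the neopentylic O2 takes the smaller acetyl last). Gain: a triol with all acyl groups removed. Demand: regioselective acylation under non-acidic conditions, since the allenyl ether is present.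

14 ⇒ 13. Three O–SiEt3 bonds are added. Reason: ethers, not esters, must flank the carbonyl during the organometallic step, and they must later come off without acid while the tertiary tert-butyldimethylsilyl ether stays. Demand: buffered fluoride, to suppress silyl migration from O1 and lactonisation.

13 ⇒ 9 + 10. The C1–C6 bond (and the O1–Si bond) is cut. Reason: a lithiated alkoxyallene is an acryloyl anion equivalent, and its addition to the C1 ketone creates the quaternary carbinol with Felkin–Anh control from the C2 silyloxy group. Gain: three carbons and one stereocentre in one operation. Demand: a non-chelating α-oxygen substituent, no acyl group near the new alkoxide, and trapping of that alkoxide in the cold before it attacks the ester.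

9 ⇒ 8 ⇒ 7 ⇒ 4 + 5. The O7–Si bond, the C7–O bond and the C1–C7 bond are cut in turn. Reason: one-carbon homologation of the C1 carboxyl to an oxygenated methyl ketone. Gain: back to a four-carbon tartrate. Demand: acid chloride formation and carbene chemistry under neutral conditions compatible with silyl ethers and the benzylic ester.

4 ⇒ 3 ⇒ 2 ⇒ 1. Silyl groups and one ester are removed, then the second ester. Reason: the C2-symmetric diester is desymmetrised by half-hydrolysis, so one carboxyl becomes C1 and the other is the carbon later lost as CO2. Gain: the chiral-pool diacid 1, which supplies C2 with the correct (S) configuration. Demand: mono-selective saponification, and an ester group that is labile to the same dilute acid as the enol ether.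

## Other disconnections considered

Alternative 1: The cut is the exocyclic C1–C7 bond together with the C7–O bond. The ring with all four ring oxygens already exists in ketone A1 (C1 carbonyl, O2 as 4-methoxybenzyl ether, O3 and O6 as silyl ethers, all-trans). A sulfonium methylide (Corey–Chaykovsky methylene transfer) would add to C1 and close to spiro-epoxide A2 with C7 trans to O2.
- In its favour: no ring construction is needed, the quaternary centre is set on a conformationally defined ring rather than by acyclic induction, and opening A2 at its primary carbon with benzoate would install the C7 benzoate and free the C1 hydroxyl in one move. On the C1/C7 array it is the better plan; steps 4 to 10 here are longer.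
- Against it: A1 has acidic hydrogens at C2 and C6 with leaving groups β to them, so the basic ylide can enolise and eliminate. The facial preference between a flanking benzyl-type ether and a silyl ether is not obvious. O3 and O6 carry the same silyl group and must still be distinguished, and the O2 ether must be exchanged for acetate.
- Comparison: equal on the need to differentiate like oxygens late. Mechanistically it is a simple polar step but base-sensitive, where the radical closure is neutral. In step count it is probably comparable once the synthesis of A1 is included.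

Alternative 2: The cuts are the C3–O and C6–O bonds. A dye-sensitised photo-oxygenation would add dioxygen across C3 and C6 of diene A3 (C1/C2 cis-diol as acetonide, C7 benzoate in place) to give endoperoxide A4, bridge anti to the acetonide. A base-induced Kornblum–DeLaMare fragmentation would then give the C6 ketone, the C3 hydroxyl and the C4=C5 double bond.
- In its favour: both missing oxygens, the enone and the C3 configuration arise in two operations, and no dehydrogenation is needed. O3 is liberated alone while O1 and O2 are tied in the acetonide, so the benzoate/acetate differentiation that costs steps 8 and 9 here becomes trivial. On step economy and on oxygen differentiation this alternative is the better one.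
- Against it: the fragmentation must remove the bridgehead hydrogen at C6, next to the quaternary C1, rather than the more accessible one at C3; the other regiochemistry gives the C3 ketone. Enantiopure A3 with a quaternary ipso-diol depends on an enzymatic arene dihydroxylation whose absolute sense must match. A3 can aromatise, ene reactions compete, and peroxides limit scale.
- Comparison: the cycloaddition is stereospecific and its facial selectivity is at least as predictable as the chair transition state here. Its risk lies after the key step (regiochemistry of peroxide opening) and in the supply of A3, whereas the chosen plan starts from tartaric acid and carries its main risk in the key step.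

Alternative 3: The cuts are C1–C2 and C5–C6. An enantioselective exo Diels–Alder reaction of 2-(benzoyloxy)acrolein A5, activated as an iminium ion by a chiral primary-ammonium catalyst, with (E)-1-acetoxybuta-1,3-diene A6 would give adduct A7 with C1 (benzoate, formyl) and C2 (acetate) cis.
- In its favour: the ring, the quaternary C1 and C2 are set in one catalytic step from two achiral pieces, and the acetate is at C2 from the start. It is the better plan in convergence. Reduction of the formyl group followed by a 1,2-benzoyl shift from tertiary O1 to primary O7 would give the carbinol/benzoate pair neatly.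
- Against it: A7 has no oxygen at C3 or C6 and its double bond is C3=C4. Placing the C3 benzoate trans to O2 with allylic transposition, and above all oxidising the unactivated C6 methylene beside the quaternary centre to a ketone, needs several steps of doubtful regiocontrol. The exo and enantioselectivity rest entirely on the catalyst.
- Comparison: it solves C1/C2 better but leaves the C3–C6 oxidation pattern open, which the chosen plan builds in from tartaric acid and the allene. Its key step is a concerted cycloaddition with a well-understood selectivity model, equal to or more predictable than the radical closure. It is shorter up to the ring and longer after it.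

Key step: step 12

## Route

Step 1
Reactants: 1 D-(−)-tartaric acid, (2S,3S)-2,3-dihydroxybutanedioic acid
Product: 2 bis(4-methoxybenzyl) (2S,3S)-2,3-dihydroxybutanedioate
Conditions: 4-MeOC6H4CH2Cl (2.1 equiv), Cs2CO3 (1.0 equiv), DMF, rt
Reagents that add atoms: 4-methoxybenzyl chloride, COc1ccc(CCl)cc1
Why: SN2 O-alkylation of the dicarboxylate with a benzylic halide; carbonate does not deprotonate the secondary hydroxyls, and no stereocentre is touched. The 4-methoxybenzyl ester is chosen because dilute acid later cleaves it in the same operation that hydrolyses the enol ether.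

Step 2
Reactants: 2 bis(4-methoxybenzyl) (2S,3S)-2,3-dihydroxybutanedioate
Product: 3 (2S,3S)-2,3-dihydroxy-4-[(4-methoxybenzyl)oxy]-4-oxobutanoic acid
Conditions: KOH (1.0 equiv), THF–H2O, 0 °C; then aq. HCl to pH 3
Reagents that add atoms: potassium hydroxide, KOH, [K+].[OH-]
Why: Half-saponification of a C2-symmetric diester (acyl–oxygen ester hydrolysis); the monocarboxylate is hydrolysed more slowly than the neutral diester and is separated from diester and diacid by acid–base extraction. The free acid becomes C1; the remaining ester carbon is the one later lost as CO2.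

Step 3
Reactants: 3 (2S,3S)-2,3-dihydroxy-4-[(4-methoxybenzyl)oxy]-4-oxobutanoic acid
Product: 4 1-(4-methoxybenzyl) 4-(triethylsilyl) (2S,3S)-2,3-bis(triethylsilyloxy)butanedioate
Conditions: Et3SiCl (3.3 equiv), imidazole, CH2Cl2, 0 °C to rt; non-aqueous work-up
Reagents that add atoms: chlorotriethylsilane, CC[Si](Cl)(CC)CC
Why: Silylation of both hydroxyls and of the acid (silyl ether and silyl ester formation). Triethylsilyl ethers are non-chelating for step 7 and removable by buffered fluoride; the silyl ester is the substrate for neutral acid chloride formation.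

Step 4
Reactants: 4 1-(4-methoxybenzyl) 4-(triethylsilyl) (2S,3S)-2,3-bis(triethylsilyloxy)butanedioate; 5 (trimethylsilyl)diazomethane
Product: 7 4-methoxybenzyl (2S,3S)-5-diazo-4-oxo-2,3-bis(triethylsilyloxy)pentanoate, via acid chloride 6 (not isolated)
Conditions: (COCl)2, DMF (cat.), CH2Cl2, 0 °C to rt; concentrate; then 5 (2 equiv), MeCN–THF, 0 °C
Reagents that add atoms: none
Why: Silyl esters are converted into acid chlorides by oxalyl chloride/DMF without free HCl, which protects the silyl ethers and the benzylic ester. Acylation of the diazoalkane (Arndt–Eistert-type diazoketone synthesis) then attaches C7.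

Step 5
Reactants: 7 4-methoxybenzyl (2S,3S)-5-diazo-4-oxo-2,3-bis(triethylsilyloxy)pentanoate
Product: 8 4-methoxybenzyl (2S,3S)-5-hydroxy-4-oxo-2,3-bis(triethylsilyloxy)pentanoate
Conditions: Rh2(OAc)4 (1 mol %), H2O (20 equiv), DME, rt
Reagents that add atoms: water, O
Why: O–H insertion of the divalent rhodium carbenoid into water gives the hydroxymethyl ketone under neutral conditions; the excess of water outruns intramolecular carbenoid pathways.

Step 6
Reactants: 8 4-methoxybenzyl (2S,3S)-5-hydroxy-4-oxo-2,3-bis(triethylsilyloxy)pentanoate
Product: 9 4-methoxybenzyl (2S,3S)-4-oxo-2,3,5-tris(triethylsilyloxy)pentanoate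
Conditions: Et3SiCl, imidazole, CH2Cl2, 0 °C
Reagents that add atoms: chlorotriethylsilane, CC[Si](Cl)(CC)CC
Why: Silylation of the primary hydroxyl under mild base that should not epimerise C2. O7 must not be acylated yet, because an ester next to the carbonyl would be attacked by the organolithium or by the tertiary alkoxide formed in step 7.

Step 7
Reactants: 9 4-methoxybenzyl (2S,3S)-4-oxo-2,3,5-tris(triethylsilyloxy)pentanoate; 10 methoxyallene (1-methoxypropa-1,2-diene)
Product: 13 4-methoxybenzyl (2S,3S,4S)-4-(tert-butyldimethylsilyloxy)-5-methoxy-2,3-bis(triethylsilyloxy)-4-[(triethylsilyloxy)methyl]hepta-5,6-dienoate, via 1-lithio-1-methoxyallene 11 (not isolated), via lithium alkoxide 12 (not isolated)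
Conditions: 10 (1.5 equiv), n-BuLi (1.25 equiv), THF, −78 to −40 °C; 9, −78 °C; then t-BuMe2SiOTf (2 equiv), −78 to −40 °C; Et3N, aq. NaHCO3
Reagents that add atoms: tert-butyldimethylsilyl trifluoromethanesulfonate, CC(C)(C)[Si](C)(C)OS(=O)(=O)C(F)(F)F
Why: 1,2-Addition of a lithiated alkoxyallene (acryloyl anion equivalent) to the ketone. The new C1 centre is set by the polar Felkin–Anh (Cornforth) model: the C2–OSiEt3 bond lies anti to the incoming nucleophile, which passes the C2 hydrogen; this gives (S) at C1, the arrangement that becomes C1–O cis to C2–O in the ring, and the non-chelating silyl ether in THF disfavours the chelate pathway that would give the C1 epimer. The alkoxide is silylated at −78 °C before it can attack the ester or take a silyl group from a neighbouring oxygen.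

Step 8
Reactants: 13 4-methoxybenzyl (2S,3S,4S)-4-(tert-butyldimethylsilyloxy)-5-methoxy-2,3-bis(triethylsilyloxy)-4-[(triethylsilyloxy)methyl]hepta-5,6-dienoate
Product: 14 4-methoxybenzyl (2S,3S,4S)-4-(tert-butyldimethylsilyloxy)-2,3-dihydroxy-4-(hydroxymethyl)-5-methoxyhepta-5,6-dienoate
Conditions: n-Bu4NF, AcOH (1:1, 3.3 equiv), THF, 0 °C
Reagents that add atoms: none
Why: Fluoride-induced desilylation; primary and secondary triethylsilyl ethers are cleaved far faster than the hindered tertiary tert-butyldimethylsilyl ether. Buffering with acetic acid suppresses silyl migration from O1 and lactonisation, and the acid-labile allenyl ether is not touched.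

Step 9
Reactants: 14 4-methoxybenzyl (2S,3S,4S)-4-(tert-butyldimethylsilyloxy)-2,3-dihydroxy-4-(hydroxymethyl)-5-methoxyhepta-5,6-dienoate; 15 benzoyl chloride; 16 acetic anhydride
Product: 18 4-methoxybenzyl (2S,3S,4S)-3-acetoxy-2-(benzoyloxy)-4-[(benzoyloxy)methyl]-4-(tert-butyldimethylsilyloxy)-5-methoxyhepta-5,6-dienoate, via dibenzoate 17 (not isolated)
Conditions: 15 (2.1 equiv), pyridine, CH2Cl2, −30 to 0 °C; then 16 (3 equiv), DMAP (cat.), 0 °C to rt
Reagents that add atoms: none
Why: Sequential nucleophilic acyl substitution governed by sterics: the primary O7 and the secondary O3 (one carbon away from the quaternary centre) should be benzoylated first, while O2, flanked by the fully substituted C1 with its bulky silyl ether, reacts only with the small acetyl donor under DMAP catalysis. This differentiates the two tartrate oxygens; no stereocentre is formed.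

Step 10
Reactants: 18 4-methoxybenzyl (2S,3S,4S)-3-acetoxy-2-(benzoyloxy)-4-[(benzoyloxy)methyl]-4-(tert-butyldimethylsilyloxy)-5-methoxyhepta-5,6-dienoate
Product: 19 (2S,3S,4S)-3-acetoxy-2-(benzoyloxy)-4-[(benzoyloxy)methyl]-4-(tert-butyldimethylsilyloxy)-5-oxohept-6-enoic acid
Conditions: CF3CO2H–CH2Cl2–H2O (5:93:2), 0 °C
Reagents that add atoms: water, O
Why: Acid-catalysed hydrolysis of the 1-methoxyallene (enol ether hydrolysis) unmasks the vinyl ketone, and the 4-methoxybenzyl ester is cleaved by acidolysis through the stabilised benzylic cation in the same flask. O2 and O7 are acylated and O1 silylated at this point, so neither oxa-Michael closure nor γ-lactonisation is possible, and the hindered tertiary silyl ether next to a carbonyl should survive the dilute acid.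

Step 11
Reactants: 19 (2S,3S,4S)-3-acetoxy-2-(benzoyloxy)-4-[(benzoyloxy)methyl]-4-(tert-butyldimethylsilyloxy)-5-oxohept-6-enoic acid; 20 N-hydroxyphthalimide
Product: 21 1,3-dioxoisoindolin-2-yl (2S,3S,4S)-3-acetoxy-2-(benzoyloxy)-4-[(benzoyloxy)methyl]-4-(tert-butyldimethylsilyloxy)-5-oxohept-6-enoate
Conditions: 20, i-PrN=C=N-i-Pr, CH2Cl2, 0 °C to rt
Reagents that add atoms: none
Why: Carbodiimide-mediated esterification gives the redox-active ester; DMAP is left out so that no nucleophilic catalyst adds to the vinyl ketone. Any epimerisation at C3 during activation is without consequence.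

Step 12
Reactants: 21 1,3-dioxoisoindolin-2-yl (2S,3S,4S)-3-acetoxy-2-(benzoyloxy)-4-[(benzoyloxy)methyl]-4-(tert-butyldimethylsilyloxy)-5-oxohept-6-enoate
Product: 22 [(1S,2S,3R)-2-acetoxy-3-(benzoyloxy)-1-(tert-butyldimethylsilyloxy)-6-oxocyclohexyl]methyl benzoate
Conditions: constant current (about 2.2 F/mol), undivided cell, reticulated vitreous carbon cathode, sacrificial Zn anode, n-Bu4NPF6 (0.1 M), CF3CH2OH (3 equiv), DMF, 5 mM, rt
Reagents that add atoms: none
Why: Cathodic single-electron transfer to the phthalimide unit gives a radical anion that fragments (N–O cleavage, loss of CO2 and phthalimide anion) to the C3 radical, which is nucleophilic through its α-benzoyloxy group and adds to the unsubstituted β-carbon C4 of the vinyl ketone; the α-keto radical at C5 is then reduced at the cathode to the enolate and protonated by trifluoroethanol. The closest known reaction type is the reductive decarboxylative Giese addition of N-(acyloxy)phthalimides to enones under electrochemical or photoredox electron transfer, used here intramolecularly. The six-membered ring closes in the 6-endo-trig mode, favoured over 5-exo because attack at C4 is polarity-matched, sterically open and leads to the stabilised α-keto radical, whereas attack at C5 would give a primary unstabilised radical. The new C3 centre is set under kinetic control by a chair-like transition state in which C7 on C1, the C2 acetate and the C3 benzoate are pseudo-equatorial and only the C1 silyloxy group is axial; a pseudo-axial benzoate would meet that silyl ether in a 1,3-diaxial clash, so the benzoate should end trans to the acetate. The radical is planar, so the C3 configuration of 21 does not matter. The step needs three selectivities: reduction of the redox-active ester before the enone (it is the more easily reduced group, and the charge is limited), ring closure before intermolecular addition (high dilution), and retention of the C2 acetate (an α-oxygenated radical is not reduced to the carbanion, so β-elimination is not expected).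

Step 13
Reactants: 22 [(1S,2S,3R)-2-acetoxy-3-(benzoyloxy)-1-(tert-butyldimethylsilyloxy)-6-oxocyclohexyl]methyl benzoate
Product: 23 [(1S,2S,3R)-2-acetoxy-3-(benzoyloxy)-1-(tert-butyldimethylsilyloxy)-6-(trimethylsilyloxy)cyclohex-5-en-1-yl]methyl benzoate
Conditions: Me3SiOTf (1.5 equiv), Et3N (3 equiv), CH2Cl2, 0 °C
Reagents that add atoms: trimethylsilyl trifluoromethanesulfonate, C[Si](C)(C)OS(=O)(=O)C(F)(F)F
Why: Soft enolisation (silyl triflate with a tertiary amine) gives the silyl enol ether; only C5 can enolise because C1 is quaternary, and ketones are silylated much faster than esters under these conditions.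

Step 14
Reactants: 23 [(1S,2S,3R)-2-acetoxy-3-(benzoyloxy)-1-(tert-butyldimethylsilyloxy)-6-(trimethylsilyloxy)cyclohex-5-en-1-yl]methyl benzoate
Product: 24 [(1S,2S,3R)-2-acetoxy-3-(benzoyloxy)-1-(tert-butyldimethylsilyloxy)-6-oxocyclohex-4-en-1-yl]methyl benzoate
Conditions: Pd(OAc)2 (1.1 equiv), MeCN, rt
Reagents that add atoms: none
Why: Saegusa–Ito oxidation: divalent palladium converts the enol ether into an α-palladated ketone, and β-hydride elimination gives the C4=C5 enone. Ligand-free conditions keep the zerovalent palladium that is formed inactive towards the new allylic benzoate.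

Step 15
Reactants: 24 [(1S,2S,3R)-2-acetoxy-3-(benzoyloxy)-1-(tert-butyldimethylsilyloxy)-6-oxocyclohex-4-en-1-yl]methyl benzoate
Product: 25 2-O-acetylzeylenone, [(1S,2S,3R)-2-acetoxy-3-(benzoyloxy)-1-hydroxy-6-oxocyclohex-4-en-1-yl]methyl benzoate
Conditions: HF·pyridine, pyridine, THF, 0 °C to rt
Reagents that add atoms: none
Why: Fluoride-mediated desilylation under acidic conditions removes the tertiary silyl ether without forming an alkoxide, so the acetate and benzoates should neither migrate to O1 nor be eliminated from the enone.

## Compound list

1 | D-(−)-tartaric acid, (2S,3S)-2,3-dihydroxybutanedioic acid | O[C@@H]([C@H](O)C(O)=O)C(O)=O | starting material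
2 | bis(4-methoxybenzyl) (2S,3S)-2,3-dihydroxybutanedioate | COc1ccc(COC(=O)[C@@H](O)[C@H](O)C(=O)OCc2ccc(OC)cc2)cc1 | intermediate
3 | (2S,3S)-2,3-dihydroxy-4-[(4-methoxybenzyl)oxy]-4-oxobutanoic acid | COc1ccc(COC(=O)[C@@H](O)[C@H](O)C(=O)O)cc1 | intermediate
4 | 1-(4-methoxybenzyl) 4-(triethylsilyl) (2S,3S)-2,3-bis(triethylsilyloxy)butanedioate | COc1ccc(COC(=O)[C@@H](O[Si](CC)(CC)CC)[C@H](O[Si](CC)(CC)CC)C(=O)O[Si](CC)(CC)CC)cc1 | intermediate
5 | (trimethylsilyl)diazomethane | C[Si](C)(C)C=[N+]=[N-] | starting material
6 | 4-methoxybenzyl (2S,3S)-4-chloro-4-oxo-2,3-bis(triethylsilyloxy)butanoate (acid chloride, not isolated) | COc1ccc(COC(=O)[C@@H](O[Si](CC)(CC)CC)[C@H](O[Si](CC)(CC)CC)C(Cl)=O)cc1 | intermediate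
7 | 4-methoxybenzyl (2S,3S)-5-diazo-4-oxo-2,3-bis(triethylsilyloxy)pentanoate | COc1ccc(COC(=O)[C@@H](O[Si](CC)(CC)CC)[C@H](O[Si](CC)(CC)CC)C(=O)C=[N+]=[N-])cc1 | intermediate
8 | 4-methoxybenzyl (2S,3S)-5-hydroxy-4-oxo-2,3-bis(triethylsilyloxy)pentanoate | COc1ccc(COC(=O)[C@@H](O[Si](CC)(CC)CC)[C@H](O[Si](CC)(CC)CC)C(=O)CO)cc1 | intermediate
9 | 4-methoxybenzyl (2S,3S)-4-oxo-2,3,5-tris(triethylsilyloxy)pentanoate | COc1ccc(COC(=O)[C@@H](O[Si](CC)(CC)CC)[C@H](O[Si](CC)(CC)CC)C(=O)CO[Si](CC)(CC)CC)cc1 | intermediate
10 | methoxyallene, 1-methoxypropa-1,2-diene | COC=C=C | starting material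
11 | 1-lithio-1-methoxyallene (not isolated) | [Li]C(OC)=C=C | intermediate
12 | lithium (2S,3S,4S)-alkoxide of the C1 carbinol, O1-lithio form of the adduct (not isolated) | COc1ccc(COC(=O)[C@@H](O[Si](CC)(CC)CC)[C@H](O[Si](CC)(CC)CC)[C@](CO[Si](CC)(CC)CC)([O-])C(OC)=C=C)cc1.[Li+] | intermediate
13 | 4-methoxybenzyl (2S,3S,4S)-4-(tert-butyldimethylsilyloxy)-5-methoxy-2,3-bis(triethylsilyloxy)-4-[(triethylsilyloxy)methyl]hepta-5,6-dienoate | COc1ccc(COC(=O)[C@@H](O[Si](CC)(CC)CC)[C@H](O[Si](CC)(CC)CC)[C@](CO[Si](CC)(CC)CC)(O[Si](C)(C)C(C)(C)C)C(OC)=C=C)cc1 | intermediate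
14 | 4-methoxybenzyl (2S,3S,4S)-4-(tert-butyldimethylsilyloxy)-2,3-dihydroxy-4-(hydroxymethyl)-5-methoxyhepta-5,6-dienoate | COc1ccc(COC(=O)[C@@H](O)[C@H](O)[C@](CO)(O[Si](C)(C)C(C)(C)C)C(OC)=C=C)cc1 | intermediate
15 | benzoyl chloride | O=C(Cl)c1ccccc1 | starting material
16 | acetic anhydride | CC(=O)OC(C)=O | starting material
17 | 4-methoxybenzyl (2S,3S,4S)-2-(benzoyloxy)-4-[(benzoyloxy)methyl]-4-(tert-butyldimethylsilyloxy)-3-hydroxy-5-methoxyhepta-5,6-dienoate (not isolated) | COc1ccc(COC(=O)[C@@H](OC(=O)c2ccccc2)[C@H](O)[C@](COC(=O)c2ccccc2)(O[Si](C)(C)C(C)(C)C)C(OC)=C=C)cc1 | intermediate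
18 | 4-methoxybenzyl (2S,3S,4S)-3-acetoxy-2-(benzoyloxy)-4-[(benzoyloxy)methyl]-4-(tert-butyldimethylsilyloxy)-5-methoxyhepta-5,6-dienoate | COc1ccc(COC(=O)[C@@H](OC(=O)c2ccccc2)[C@H](OC(C)=O)[C@](COC(=O)c2ccccc2)(O[Si](C)(C)C(C)(C)C)C(OC)=C=C)cc1 | intermediate
19 | (2S,3S,4S)-3-acetoxy-2-(benzoyloxy)-4-[(benzoyloxy)methyl]-4-(tert-butyldimethylsilyloxy)-5-oxohept-6-enoic acid | OC(=O)[C@@H](OC(=O)c1ccccc1)[C@H](OC(C)=O)[C@](COC(=O)c1ccccc1)(O[Si](C)(C)C(C)(C)C)C(=O)C=C | intermediate
20 | N-hydroxyphthalimide | ON1C(=O)c2ccccc2C1=O | starting material
21 | 1,3-dioxoisoindolin-2-yl (2S,3S,4S)-3-acetoxy-2-(benzoyloxy)-4-[(benzoyloxy)methyl]-4-(tert-butyldimethylsilyloxy)-5-oxohept-6-enoate (key-step precursor, O1-silylated) | O=C(ON1C(=O)c2ccccc2C1=O)[C@@H](OC(=O)c1ccccc1)[C@H](OC(C)=O)[C@](COC(=O)c1ccccc1)(O[Si](C)(C)C(C)(C)C)C(=O)C=C | intermediate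
22 | [(1S,2S,3R)-2-acetoxy-3-(benzoyloxy)-1-(tert-butyldimethylsilyloxy)-6-oxocyclohexyl]methyl benzoate (key-step product, O1-silylated 4,5-dihydro target) | CC(=O)O[C@H]1[C@H](OC(=O)c2ccccc2)CCC(=O)[C@]1(O[Si](C)(C)C(C)(C)C)COC(=O)c1ccccc1 | intermediate
23 | [(1S,2S,3R)-2-acetoxy-3-(benzoyloxy)-1-(tert-butyldimethylsilyloxy)-6-(trimethylsilyloxy)cyclohex-5-en-1-yl]methyl benzoate | CC(=O)O[C@H]1[C@H](OC(=O)c2ccccc2)CC=C(O[Si](C)(C)C)[C@]1(O[Si](C)(C)C(C)(C)C)COC(=O)c1ccccc1 | intermediate
24 | [(1S,2S,3R)-2-acetoxy-3-(benzoyloxy)-1-(tert-butyldimethylsilyloxy)-6-oxocyclohex-4-en-1-yl]methyl benzoate | CC(=O)O[C@H]1[C@H](OC(=O)c2ccccc2)C=CC(=O)[C@]1(O[Si](C)(C)C(C)(C)C)COC(=O)c1ccccc1 | intermediate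
25 | 2-O-acetylzeylenone, [(1S,2S,3R)-2-acetoxy-3-(benzoyloxy)-1-hydroxy-6-oxocyclohex-4-en-1-yl]methyl benzoate | CC(=O)O[C@H]1[C@H](OC(=O)c2ccccc2)C=CC(=O)[C@]1(O)COC(=O)c1ccccc1 | target

## Step count and least certain steps

Total step count: 15. Longest linear sequence: 15 steps (1 to 25); 5, 10, 15, 16 and 20 are commercial and enter directly.

Step 12 (key step). Most likely to go wrong: poor facial selectivity at C3, because the preference for the chair with a pseudo-equatorial benzoate rests on modest conformational energy differences. A second risk is loss of the C3 radical by hydrogen abstraction from the solvent or by further reduction near the electrode before the comparatively slow 6-endo closure.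
Fallback: the approach changes from electrode-driven reduction to a light-driven group-transfer chain that can be run cold. Setting out from 19, coupling with 1-hydroxypyridine-2(1H)-thione and diisopropylcarbodiimide would give the thiohydroxamate (Barton) ester F1. Visible-light photolysis of F1 in dilute solution at low temperature generates the same C3 radical away from any electrode; after 6-endo closure the C5 radical takes the pyridylthio group from a second molecule of F1, giving the 5-(pyridin-2-ylsulfanyl) ketone F2. Oxidation with 3-chloroperbenzoic acid at −78 °C would give the sulfoxide F3, whose thermal syn-elimination gives the C4=C5 enone. The sequence comes back to the route at 24, so steps 13 and 14 are not needed.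

Step 7. Most likely to go wrong: attack of the organolithium on the benzylic ester or deprotonation next to the carbonyl, closure of the tertiary alkoxide onto the ester before it is silylated, or erosion of Felkin–Anh control by partial chelation of the triethylsilyl ether.
Fallback: the ester is taken out of the step. Setting out from 9, hydrogenolysis (H2, Pd/C, EtOAc) would give the keto acid (2S,3S)-4-oxo-2,3,5-tris(triethylsilyloxy)pentanoic acid F4. Its lithium carboxylate, formed with a first equivalent of 11, is neither electrophilic nor able to lactonise; a second equivalent of 11 adds to the ketone, and excess t-BuMe2SiOTf silylates alkoxide and carboxylate to give the bis-silylated adduct (tert-butyldimethylsilyl ester) F5. Treatment of F5 with KHCO3 in wet DMF followed by 4-methoxybenzyl chloride re-forms the benzylic ester, and the sequence comes back at 13.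

Step 9. Most likely to go wrong: incomplete discrimination between O3 and O2 in the benzoylation (benzoyl at O2), or migration of an acyl or silyl group between neighbouring oxygens under the basic conditions.
Fallback: the regiocontrol is moved from simple sterics to a tin acetal. Setting out from 14, one equivalent of 15 with 2,4,6-collidine at −40 °C would benzoylate only the primary O7, giving the mono-benzoate F6. Benzoylation of F6 with 15 in the presence of catalytic Me2SnCl2 and K2CO3 in THF proceeds through a stannylene acetal of the O2/O3 diol, which directs the acyl group to the less hindered, more acidic O3. The sequence comes back at 17, which is acetylated as in step 9 to give 18.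

Step 14. Most likely to go wrong: ionisation of the newly allylic C3 benzoate by the zerovalent palladium that forms, followed by elimination towards an aromatic ring, or simple protodesilylation back to 22.
Fallback: a metal-free dehydrogenation. Setting out from 23, PhSeCl at −78 °C would give the α-phenylselanyl ketone F7. Oxidation with H2O2/pyridine at 0 °C gives the selenoxide F8, which undergoes syn-elimination towards C4 (the only β-hydrogens), and the sequence comes back at 24.

## Further compounds

F1 | step 12 | 2-thioxopyridin-1(2H)-yl (2S,3S,4S)-3-acetoxy-2-(benzoyloxy)-4-[(benzoyloxy)methyl]-4-(tert-butyldimethylsilyloxy)-5-oxohept-6-enoate | S=C1C=CC=CN1OC(=O)[C@@H](OC(=O)c1ccccc1)[C@H](OC(C)=O)[C@](COC(=O)c1ccccc1)(O[Si](C)(C)C(C)(C)C)C(=O)C=C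
F2 | step 12 | [(1S,2S,3R)-2-acetoxy-3-(benzoyloxy)-1-(tert-butyldimethylsilyloxy)-6-oxo-5-(pyridin-2-ylsulfanyl)cyclohexyl]methyl benzoate (C5 epimers) | CC(=O)O[C@H]1[C@H](OC(=O)c2ccccc2)CC(Sc2ccccn2)C(=O)[C@]1(O[Si](C)(C)C(C)(C)C)COC(=O)c1ccccc1
F3 | step 12 | [(1S,2S,3R)-2-acetoxy-3-(benzoyloxy)-1-(tert-butyldimethylsilyloxy)-6-oxo-5-(pyridin-2-ylsulfinyl)cyclohexyl]methyl benzoate | CC(=O)O[C@H]1[C@H](OC(=O)c2ccccc2)CC(S(=O)c2ccccn2)C(=O)[C@]1(O[Si](C)(C)C(C)(C)C)COC(=O)c1ccccc1
F4 | step 7 | (2S,3S)-4-oxo-2,3,5-tris(triethylsilyloxy)pentanoic acid | OC(=O)[C@@H](O[Si](CC)(CC)CC)[C@H](O[Si](CC)(CC)CC)C(=O)CO[Si](CC)(CC)CC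
F5 | step 7 | tert-butyldimethylsilyl (2S,3S,4S)-4-(tert-butyldimethylsilyloxy)-5-methoxy-2,3-bis(triethylsilyloxy)-4-[(triethylsilyloxy)methyl]hepta-5,6-dienoate | CC(C)(C)[Si](C)(C)OC(=O)[C@@H](O[Si](CC)(CC)CC)[C@H](O[Si](CC)(CC)CC)[C@](CO[Si](CC)(CC)CC)(O[Si](C)(C)C(C)(C)C)C(OC)=C=C
F6 | step 9 | 4-methoxybenzyl (2S,3S,4S)-4-[(benzoyloxy)methyl]-4-(tert-butyldimethylsilyloxy)-2,3-dihydroxy-5-methoxyhepta-5,6-dienoate | COc1ccc(COC(=O)[C@@H](O)[C@H](O)[C@](COC(=O)c2ccccc2)(O[Si](C)(C)C(C)(C)C)C(OC)=C=C)cc1
F7 | step 14 | [(1S,2S,3R)-2-acetoxy-3-(benzoyloxy)-1-(tert-butyldimethylsilyloxy)-6-oxo-5-(phenylselanyl)cyclohexyl]methyl benzoate | CC(=O)O[C@H]1[C@H](OC(=O)c2ccccc2)CC([Se]c2ccccc2)C(=O)[C@]1(O[Si](C)(C)C(C)(C)C)COC(=O)c1ccccc1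
F8 | step 14 | [(1S,2S,3R)-2-acetoxy-3-(benzoyloxy)-1-(tert-butyldimethylsilyloxy)-6-oxo-5-(phenylseleninyl)cyclohexyl]methyl benzoate | CC(=O)O[C@H]1[C@H](OC(=O)c2ccccc2)CC([Se](=O)c2ccccc2)C(=O)[C@]1(O[Si](C)(C)C(C)(C)C)COC(=O)c1ccccc1
A1 | alternative 1 | all-trans 3,6-bis(tert-butyldimethylsilyloxy)-2-[(4-methoxybenzyl)oxy]cyclohex-4-en-1-one | COc1ccc(CO[C@H]2[C@H](O[Si](C)(C)C(C)(C)C)C=C[C@@H](O[Si](C)(C)C(C)(C)C)C2=O)cc1
A2 | alternative 1 | spiro-epoxide at C1 with C7 trans to the C2 oxygen | COc1ccc(CO[C@H]2[C@H](O[Si](C)(C)C(C)(C)C)C=C[C@@H](O[Si](C)(C)C(C)(C)C)[C@]23CO3)cc1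
A3 | alternative 2 | acetonide of cis-1-(benzoyloxymethyl)cyclohexa-3,5-diene-1,2-diol | CC1(C)O[C@H]2C=CC=C[C@]2(O1)COC(=O)c1ccccc1
A4 | alternative 2 | C3,C6-endoperoxide, peroxide bridge anti to the acetonide | CC1(C)O[C@H]2[C@H]3C=C[C@H](OO3)[C@]2(O1)COC(=O)c1ccccc1
A5 | alternative 3 | 2-(benzoyloxy)acrolein | C=C(OC(=O)c1ccccc1)C=O
A6 | alternative 3 | (E)-1-acetoxybuta-1,3-diene | CC(=O)O/C=C/C=C
A7 | alternative 3 | 2-acetoxy-1-(benzoyloxy)cyclohex-3-ene-1-carbaldehyde, oxygens cis | CC(=O)O[C@H]1C=CCC[C@]1(OC(=O)c1ccccc1)C=O
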